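(The runs are simulated on assumed constants, and the scatter is random.)

A product ratio read after a reaction has gone quiet is easily taken for a ratio of rates, though it may be a ratio of equilibrium constants: kinetic against thermodynamic control.

| flask | substrate | partner | remark | time |
|---|---|---|---|---|
| ochre | 0.070 M | 0.90 equiv | run made earlier |  |
| violet | 0.11 M | 0.90 equiv | run made earlier |  |
| green | 0.050 M | 0.45 equiv | run made earlier |  |
| flask | 0.050 M | 0.900 equiv |  | 4.0 min |

| run | time / min | target / % | isomer of the product / % |
|---|---|---|---|
| ochre | 0.667 | 47.8 | 23.0 |
| ochre | 1.33 | 46.3 | 22.4 |
| ochre | 2.00 | 46.2 | 22.1 |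
| ochre | 2.50 | 45.4 | 22.3 |
| violet | 0.333 | 49.5 | 23.7 |
| violet | 0.833 | 51.2 | 23.8 |
| violet | 1.50 | 50.1 | 23.0 |
| violet | 2.50 | 48.9 | 25.0 |
| green | 0.200 | 22.7 | 8.1 |
| green | 0.417 | 27.2 | 13.0 |
| green | 1.00 | 25.2 | 9.7 |
| green | 2.50 | 24.1 | 12.7 |

(readings scatter by 1 percentage point)

- share of target in target plus isomer of the product at 0.20 s
- share of target in target plus isomer of the product at 4.0 min
- which of target and isomer of the product there is more of at 4.0 min

1. First instants. Substrate and partner meet, and both products come from this same pair by the same order. The ratio of their forward rates is therefore independent of concentration. The nearest evidence is the first readings of the ochre, violet and green runs, which pool to a target share of 68.6%.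

2. Middle. In the ochre run the fast rise lies before the first reading: target reads 47.8% at 0.667 min and 45.4% at 2.50 min. From here, any reversal lets the two products exchange through substrate and partner.

3. End. If both steps stand at equilibrium, both products face the same [substrate][partner]. So [target]/[isomer of the product] then equals the ratio of the equilibrium constants.

4. The quantity to carry is the late share, target over target plus isomer of the product, pooled from the last readings of the same runs: 66.4%. It lies 2.2 percentage points below the early share, against a scatter of 1 point per reading, so the fall is a hint. The reckoning here commits to 68.6% at 0.20 s and 66.4% at 4.0 min, with target ahead.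

The forecast gives 69% and 67%, with target ahead, noting “no real dependence on concentration”.

The flask gives 69.1% and 66.7%, with 42.6% target against 21.2% isomer of the product.

    substrate + partner ⇌ target (K = 140 M⁻¹, k = 2.10 M⁻¹ s⁻¹)
    substrate + partner ⇌ isomer of the product (K = 70.0 M⁻¹, k = 0.941 M⁻¹ s⁻¹)
    2 partner → self-condensation product (k = 0.0874 M⁻¹ s⁻¹)

In this flask at 4.00 min, the forward step to isomer of the product alone gives substrate a half-life of 1.5 min, shorter than the time allowed. Over the run, backward turnover in that step is 76% of the forward one, and in the step to target 78%. The late share applied to this flask's pair gives 42.4% target, beside the 42.6% it holds. In the neighbour with 0.20 M of substrate, 49.8% target and the late share give 25.2% isomer of the product, and that flask holds 24.9%.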